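## Retrosynthetic overview

- The target is a cis-fused 3,6-diaryl-furo[3,4-c]furan-1-one with both aryl groups exo. The last disconnection is the three aryl O–CH3 bonds of a guaiacyl/syringyl precursor.
- Key disconnection: the C3a–C6a (β–β') bond and both benzylic C–O bonds are opened at once to two phenoxyl radicals. One is a feruloyl amide carrying a C2-symmetric pyrrolidine auxiliary, the other is sinapyl alcohol.
- Ring order in the forward sense: radical β–β' hetero-coupling gives a bis(quinone methide). The tetrahydrofuran ring closes when the CH2OH adds to the feruloyl-derived quinone methide. The lactone ring closes when the amide oxygen adds to the sinapyl-derived quinone methide, and hydrolysis of the resulting iminium ether expels the auxiliary.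
- Building blocks: ferulic acid plus (2S,5S)-2,5-dimethylpyrrolidine (amide coupling); sinapic acid → ethyl ester → sinapyl alcohol.

Assumption: the facial sense of the key coupling follows the s-cis amide radical model given in step 4 and has not been tested on this substrate; the ee of the coupling product is checked by chiral HPLC and raised by one recrystallisation; the auxiliary is used as its free base and recovered from step 4.

## Route

Step 1
Reactants: 1 ferulic acid [(E)-4-hydroxy-3-methoxycinnamic acid]; 2 (2S,5S)-2,5-dimethylpyrrolidine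
Product: 4 (E)-1-[(2S,5S)-2,5-dimethylpyrrolidin-1-yl]-3-(4-hydroxy-3-methoxyphenyl)prop-2-en-1-one, via benzotriazol-1-yl ferulate 3 (not isolated)
Conditions: DCC (1.1 equiv), HOBt (1.1 equiv), THF, 0 °C, 1 h; then 2 (1.3 equiv), rt → 40 °C, 16 h
Reagents that add atoms: none
Why: Carbodiimide/HOBt amide coupling, in which the secondary amine is far more nucleophilic than the free phenol towards active ester 3, so no phenol protection is needed; no stereocentre is formed and the two auxiliary centres are untouched.

Step 2
Reactants: 5 sinapic acid [(E)-4-hydroxy-3,5-dimethoxycinnamic acid]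
Product: 6 ethyl (E)-3-(4-hydroxy-3,5-dimethoxyphenyl)prop-2-enoate (ethyl sinapate)
Conditions: EtOH, H2SO4 (cat.), reflux, 12 h
Reagents that add atoms: ethanol, CCO
Why: Fischer esterification driven by ethanol as solvent; no stereocentre is formed and the E-alkene is untouched.

Step 3
Reactants: 6 ethyl sinapate
Product: 8 sinapyl alcohol [(E)-4-(3-hydroxyprop-1-en-1-yl)-2,6-dimethoxyphenol], via sinapaldehyde 7 (not isolated)
Conditions: i-Bu2AlH (4.2 equiv), toluene, 0 °C, 1 h; aq. KNaC4H4O6 work-up
Reagents that add atoms: none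
Why: 1,2-selective ester-to-allylic-alcohol reduction with i-Bu2AlH through aldehyde 7, the phenol being masked in the flask as its aluminium phenoxide; no stereocentre is formed and the E geometry is retained.

Step 4
Reactants: 4 feruloyl amide (2.0 equiv); 8 sinapyl alcohol (1.0 equiv)
Product: 11 (3S,3aR,6S,6aS)-3-(4-hydroxy-3,5-dimethoxyphenyl)-6-(4-hydroxy-3-methoxyphenyl)tetrahydro-1H,3H-furo[3,4-c]furan-1-one, via bis-quinone-methide 9 (not isolated), via iminium ether zwitterion 10 (not isolated)
Conditions: Ag2O (1.2 equiv), CH2Cl2–acetone 4:1, −10 °C, 8 added over 6 h, then 0 °C, 6 h; filter; 0.5 M aq. citric acid–THF, rt, 1 h; SiO2, then recrystallisation (EtOAc–hexane)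
Reagents that add atoms: water, O
Why: Proposed new method: Ag2O oxidises both phenols to phenoxyl radicals that couple C8 (feruloyl) to Cβ (sinapyl); in the s-cis tertiary amide the C8–H lies next to one methyl-bearing pyrrolidine carbon, whose methyl shields the Re face of C8, so the sinapyl radical bonds to the Si face and fixes C6a as S; of the resulting bis(quinone methides) only the (2R,3R) isomer 9 can close to a cis-fused bicycle, which fixes C3a as R; 5-exo addition of the CH2OH to the guaiacyl quinone methide sets C6 and 5-exo addition of the amide oxygen to the syringyl quinone methide sets C3, each with the aryl group trans to the neighbouring ring substituent (exo); water then hydrolyses iminium ether 10 to the lactone and releases amine 2; closest known reaction types are the dehydrogenative 8–β coupling of ferulates with monolignols by Ag2O or peroxidase, face-selective radical reactions of 2,5-dimethylpyrrolidine amides, and the iodolactonisation of tertiary γ,δ-unsaturated amides with loss of the amine.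

Step 5
Reactants: 11 trimethyl ether lactone
Product: 12 (3S,3aR,6S,6aS)-6-(3,4-dihydroxyphenyl)-3-(3,4,5-trihydroxyphenyl)tetrahydro-1H,3H-furo[3,4-c]furan-1-one (CNP0290035.1)
Conditions: AlCl3 (6 equiv), pyridine (25 equiv), ClCH2CH2Cl, 60 °C, 24 h, Ar; then cold 1 M HCl, EtOAc, aq. Na2S2O4 wash; C18 chromatography
Reagents that add atoms: none
Why: Ortho-hydroxy-directed aryl methyl ether cleavage (AlCl3–pyridine, SN2 attack of pyridine on the methyl of the aluminium-chelated guaiacol and syringol units), possible because all three OCH3 groups sit ortho to a phenol oxygen; the pyridine-buffered medium is expected to leave the lactone and the benzylic C–O bonds intact, so no stereocentre is touched.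

## Compound list

1 | ferulic acid, (E)-4-hydroxy-3-methoxycinnamic acid | COc1cc(/C=C/C(=O)O)ccc1O | starting material
2 | (2S,5S)-2,5-dimethylpyrrolidine (trans, C2-symmetric) | C[C@H]1CC[C@H](C)N1 | starting material
3 | benzotriazol-1-yl (E)-3-(4-hydroxy-3-methoxyphenyl)prop-2-enoate | COc1cc(/C=C/C(=O)On2nnc3ccccc32)ccc1O | intermediate
4 | (E)-1-[(2S,5S)-2,5-dimethylpyrrolidin-1-yl]-3-(4-hydroxy-3-methoxyphenyl)prop-2-en-1-one | COc1cc(/C=C/C(=O)N2[C@@H](C)CC[C@@H]2C)ccc1O | intermediate
5 | sinapic acid, (E)-4-hydroxy-3,5-dimethoxycinnamic acid | COc1cc(/C=C/C(=O)O)cc(OC)c1O | starting material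
6 | ethyl (E)-3-(4-hydroxy-3,5-dimethoxyphenyl)prop-2-enoate | CCOC(=O)/C=C/c1cc(OC)c(O)c(OC)c1 | intermediate
7 | sinapaldehyde, (E)-3-(4-hydroxy-3,5-dimethoxyphenyl)prop-2-enal | COc1cc(/C=C/C=O)cc(OC)c1O | intermediate
8 | sinapyl alcohol, (E)-4-(3-hydroxyprop-1-en-1-yl)-2,6-dimethoxyphenol | COc1cc(/C=C/CO)cc(OC)c1O | intermediate
9 | (2R,3R)-4-(3,5-dimethoxy-4-oxocyclohexa-2,5-dien-1-ylidene)-1-[(2S,5S)-2,5-dimethylpyrrolidin-1-yl]-3-(hydroxymethyl)-2-[(3-methoxy-4-oxocyclohexa-2,5-dien-1-ylidene)methyl]butan-1-one | O=C(N1[C@@H](C)CC[C@@H]1C)[C@H](C=C2C=CC(=O)C(OC)=C2)[C@H](CO)C=C3C=C(OC)C(=O)C(OC)=C3 | intermediate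
10 | (2S,5S)-1-[(3S,3aR,6S,6aS)-3-(3,5-dimethoxy-4-oxidophenyl)-6-(4-hydroxy-3-methoxyphenyl)tetrahydro-1H,3H-furo[3,4-c]furan-1-ylidene]-2,5-dimethylpyrrolidinium | C[C@H]1CC[C@H](C)[N+]1=C2O[C@H](c4cc(OC)c([O-])c(OC)c4)[C@H]3CO[C@H](c5ccc(O)c(OC)c5)[C@@H]23 | intermediate
11 | (3S,3aR,6S,6aS)-3-(4-hydroxy-3,5-dimethoxyphenyl)-6-(4-hydroxy-3-methoxyphenyl)tetrahydro-1H,3H-furo[3,4-c]furan-1-one (cis-fused, both aryl groups exo) | O=C1O[C@H](c2cc(OC)c(O)c(OC)c2)[C@H]2CO[C@H](c3ccc(O)c(OC)c3)[C@@H]12 | intermediate
12 | (3S,3aR,6S,6aS)-6-(3,4-dihydroxyphenyl)-3-(3,4,5-trihydroxyphenyl)tetrahydro-1H,3H-furo[3,4-c]furan-1-one | O=C1O[C@H](c2cc(O)c(O)c(O)c2)[C@H]2CO[C@H](c3ccc(O)c(O)c3)[C@@H]12 | target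

## Step count and risks

Total step count: 5. Longest linear sequence: 4 steps (5 → 6 → 8 → 11 → 12).

The three steps most likely to fail:

**Step 4 (key coupling).** Homo-coupling of 8 to syringaresinol and 8–5 or 8–O–4 dimers of 4 compete with the hetero-coupling, so the yield is likely to be low (about 15–25% estimated). The facial bias in an early radical–radical transition state may be smaller than in radical additions. Water may capture the syringyl quinone methide before the amide oxygen does, which is why the acidic work-up is included. The fallback sets out from 1 and 8 and comes back at 11. Free ferulic acid 1 and sinapyl alcohol 8 are co-oxidised with FeCl3·6H2O in aqueous acetone at room temperature, where the carboxylic acid itself traps the quinone methide. This gives racemic 11, that is 11 together with its mirror image, the (3R,3aS,6R,6aR)-trimethyl ether lactone F1, which is removed by preparative chiral SFC on an amylose tris(3,5-dimethylphenylcarbamate) phase. Step 1 is then not needed and 11 goes on to step 5.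

**Step 5 (triple demethylation).** The second syringyl OCH3 may cleave slowly. The free para-phenols can open the benzylic C–O bonds through a quinone methide or benzylic cation and epimerise C3 or C6. The pyrogallol product is air-sensitive. The fallback sets out from 11 and comes back at 12. The two para-phenols are acetylated (Ac2O, pyridine, rt) to the 4,4'-di-O-acetyl trimethyl ether F2, whose rings can no longer support a quinone methide or a stabilised benzylic cation. The methyl ethers are then cleaved with BBr3 in CH2Cl2 at −78 → −20 °C to give the 4,4'-di-O-acetyl pentahydroxy lactone F3. The acetates are removed with N2H4·AcOH in DMF at room temperature under argon to give 12.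

**Step 1 (amide coupling).** The α,α'-disubstituted amine acylates slowly, so N-acylurea formation and phenol O-acylation can take over. The fallback sets out from 2 and comes back at 4. Amine 2 is heated with Meldrum's acid in toluene at 100 °C to give 3-[(2S,5S)-2,5-dimethylpyrrolidin-1-yl]-3-oxopropanoic acid F4. This is condensed with commercial vanillin (pyridine, piperidine cat., 90 °C; Knoevenagel–Doebner condensation with decarboxylation) to give 4 directly as the E-amide.

## Further compounds

F1 | step 4 | (3R,3aS,6R,6aR)-3-(4-hydroxy-3,5-dimethoxyphenyl)-6-(4-hydroxy-3-methoxyphenyl)tetrahydro-1H,3H-furo[3,4-c]furan-1-one (enantiomer of 11) | O=C1O[C@@H](c2cc(OC)c(O)c(OC)c2)[C@@H]2CO[C@@H](c3ccc(O)c(OC)c3)[C@H]12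
F2 | step 5 | (3S,3aR,6S,6aS)-3-(4-acetoxy-3,5-dimethoxyphenyl)-6-(4-acetoxy-3-methoxyphenyl)tetrahydro-1H,3H-furo[3,4-c]furan-1-one | O=C1O[C@H](c2cc(OC)c(OC(C)=O)c(OC)c2)[C@H]2CO[C@H](c3ccc(OC(C)=O)c(OC)c3)[C@@H]12
F3 | step 5 | (3S,3aR,6S,6aS)-3-(4-acetoxy-3,5-dihydroxyphenyl)-6-(4-acetoxy-3-hydroxyphenyl)tetrahydro-1H,3H-furo[3,4-c]furan-1-one | O=C1O[C@H](c2cc(O)c(OC(C)=O)c(O)c2)[C@H]2CO[C@H](c3ccc(OC(C)=O)c(O)c3)[C@@H]12
F4 | step 1 | 3-[(2S,5S)-2,5-dimethylpyrrolidin-1-yl]-3-oxopropanoic acid | OC(=O)CC(=O)N1[C@@H](C)CC[C@@H]1C
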